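The readings are calculated with constants of no real substance; scatter was added.

In a closed, stirred vessel held at one temperature, starting material turns into target in the presence of a first and a second nucleophile. Four flasks, birch, larch, alder and cedar, differ in temperature.

| setting | Friday's | Monday's | Tuesday's | birch | larch | alder | cedar |
|---|---|---|---|---|---|---|---|
| starting material | 0.050 M | 0.075 M | 0.10 M | 0.10 M | 0.10 M | 0.10 M | 0.10 M |
| first nucleophile | 0.30 M | 0.30 M | 0.15 M | 0.300 M | 0.300 M | 0.300 M | 0.300 M |
| second nucleophile | 0.095 M | 0.095 M | 0.095 M | 0.0950 M | 0.0950 M | 0.0950 M | 0.0950 M |
| temperature | −45 °C | −10 °C | −45 °C | −20 °C | −40 °C | 20 °C | 0 °C |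
| remark | run made earlier | run made earlier | run made earlier |  |  |  |  |
| time |  |  |  | 2.5 min | 2.5 min | 2.5 min | 2.5 min |

- Friday's (time / min: target / %, starting material / %): 0.667: 0.2, 99.7; 2.50: 1.9, 98.3; 5.00: 3.1, 95.8; 6.00: 3.5, 96.1; 8.00: 5.0, 95.1
- Monday's (time / s: target / %, starting material / %): 10.0: 14.4, 84.0; 25.0: 32.6, 64.8; 50.0: 55.8, 41.1; 80.0: 72.8, 24.7; 90.0: 76.8, 19.5
- Tuesday's (time / min: target / %, starting material / %): 0.667: 0, 99.0; 1.33: 0.8, 99.1; 2.50: 1.2, 98.4; 5.00: 2.7, 97.5; 8.00: 4.1, 95.4

(scatter of a reading: 0.5 percentage points)

- the flask with the highest amount of target, in percent of the starting material charged ("all alike" if they lie within 1.5 percentage points) (birch / larch / alder / cedar / all alike)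
- final target, as a percentage of the starting material charged, in birch
- final target, as a percentage of the starting material charged, in larch
- final target, as a percentage of the starting material charged, in alder
- final target, as a percentage of the starting material charged, in cedar



Friday's and Tuesday's runs stood at the same temperature, −45 °C. After 8.00 min they had lost 4.90 % and 4.60 % of their starting material, though Tuesday's run had half the first nucleophile and twice the starting material. A loss of the same fraction per minute whatever the charge is first order, with a rate constant k, so I placed the first nucleophile after the rate-limiting step. Monday's last reading, at −10 °C, gives k as the logarithm of charged over remaining, divided by time: 1.09 min⁻¹.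

Next I needed to know how much of the lost starting material ends as target. Dividing the rate at which target rises by the rate at which starting material falls removes time, and the amounts at one reading give that ratio's mean up to that reading, not its value at each moment. I took Monday's last reading, where the turnover stands largest against the scatter. It gives s = 95.4 %, the selectivity: target gained per starting material lost, taken as a mean over the run up to that reading. As an estimate, I reckoned target as s times the conversion.

Monday's k over 2.5 min leaves 6.55 % of the starting material, and cedar and alder are warmer than Monday's run. So my own reckoning put both near s. Birch and larch are colder than Monday's run, so I put them lower, by their unconverted part.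

The forecast named cedar, with 47 % in birch, 3.3 % in larch, 92 % in alder, below my s, and 94 % in cedar, noting that “Later loss of target by the second nucleophile, or poorer selectivity when hot, remains possible”.

The flasks gave 48.7 % in birch, 3.30 % in larch, 79.9 % in alder and 95.1 % in cedar, so cedar held the most.

    starting material → intermediate (k = 0.00470 s⁻¹, Ea = 73.0 kJ mol⁻¹)
    first nucleophile + intermediate → target (k = 31.0 M⁻¹ s⁻¹, Ea = 46.0 kJ mol⁻¹)
    second nucleophile + intermediate → other capture product (k = 8.40 M⁻¹ s⁻¹, Ea = 48.0 kJ mol⁻¹)
    2 second nucleophile → self-condensation product (k = 0.150 M⁻¹ s⁻¹, Ea = 54.0 kJ mol⁻¹)
    target → over-reaction product (k = 5.40 × 10⁻⁶ s⁻¹, Ea = 83.0 kJ mol⁻¹)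
    (constants at −20 °C)

Between larch and alder, the largest single effect is what the temperature does to the making of intermediate from starting material: without it, their gap of 77 percentage points stands at −0.075 points. But alder parted from my reckoning. With 0 % starting material left in alder, s gives 95.4 %, yet alder held 79.9 %, beside 15.2 % of over-reaction product. Part of the answer is the loss of target to over-reaction product: alder run without that step holds 95.1 %. So s counts what capture makes, and the target's later loss comes on top. A flask like cedar kept at −25 °C ended with 70.4 % starting material, so s gives 28.2 % of target there; the computed flask holds 28.3 %.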